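**Retrosynthetic overview**

1. Rings A (2-hydroxy-5-allylphenyl) and B (4-hydroxy-3-allylphenyl) are taken intact from honokiol 1; its ring B phenol is masked as the TIPS ether 2, so ring A carries the only free OH.
2. Ring C is taken intact from (R)-(−)-α-phellandrene 3; protonation gives the piperityl allyl cation 4 that the plant is thought to use.
3. Key disconnection: the aryl–C bond between ring A and ring C. Forward, the free phenol of 2 attacks cation 4 through its open ortho carbon, anti to the isopropyl group, to give 5; the stereocentre of 3 sets the new one.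
4. Last disconnection: O–Si. Bu4NF frees the ring B phenol of 5 to give target 6.
5. Ring order: no ring is built in the flask. A and B arrive together in 1, C arrives in 3, and the route only joins them.

Assumption: honokiol 1 and (R)-(−)-α-phellandrene 3 of checked enantiomeric purity are bought, and 3 is distilled before use.

**Route**

Step 1
Reactants: 1 honokiol (3',5-diallylbiphenyl-2,4'-diol)
Product: 2 4'-O-TIPS-honokiol (4-allyl-2-[3-allyl-4-(triisopropylsilyloxy)phenyl]phenol)
Conditions: TIPSCl (1.05 equiv), imidazole (2.5 equiv), DMF, 0 °C to rt
Reagents that add atoms: triisopropylsilyl chloride (TIPSCl), CC(C)[Si](Cl)(C(C)C)C(C)C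
Why: Imidazole-mediated silyl ether formation, in which the bulky silyl chloride is expected to prefer the 4'-OH (more acidic through its para-aryl group, flanked only by a flexible allyl CH2) over the 2-OH (pressed against the twisted ring B), with the minor 2-O isomer and the bis-silyl ether removed on silica and returned to 1 with Bu4NF; no stereocentre is involved.

Step 2
Reactants: 2 4'-O-TIPS-honokiol; 3 (R)-(−)-α-phellandrene [(5R)-2-methyl-5-(propan-2-yl)cyclohexa-1,3-diene]
Product: 5 4-allyl-2-(3-allyl-4-triisopropylsilyloxyphenyl)-6-((1R,6R)-3-methyl-6-isopropylcyclohex-2-en-1-yl)phenol, via piperityl cation tosylate 4 (not isolated)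
Conditions: TsOH·H2O (10 mol%), CH2Cl2, 0 °C to rt, 3 (1.5 equiv) added over 2 h; NaHCO3 quench
Reagents that add atoms: none
Why: Brønsted acid-catalysed hydroarylation of a 1,3-diene (Friedel–Crafts allylation, an atom-economic addition with no co-product): protonation of 3 at its methyl-substituted diene terminus gives allyl cation 4, and the only free phenol (ring A, para position held by allyl, other ortho position held by ring B) attacks through its open ortho carbon at the secondary cation terminus anti to the neighbouring isopropyl group, so the (R) centre of 3 is carried over untouched and sets the new aryl-bearing centre trans to it (1R,6R), while the bulky, less donating OTIPS group keeps ring B out and stops its o-allylphenol from cyclising.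

Step 3
Reactants: 5 4'-O-TIPS derivative of the target
Product: 6 the target (4-allyl-2-(3-allyl-4-hydroxyphenyl)-6-[(1R,6R)-3-methyl-6-(propan-2-yl)cyclohex-2-en-1-yl]phenol)
Conditions: Bu4NF (1.2 equiv), AcOH (1.2 equiv), THF, 0 °C to rt
Reagents that add atoms: none
Why: Fluoride-induced cleavage of an aryl silyl ether, driven by the strong Si–F bond and buffered with AcOH so that no free phenoxide is exposed; the three alkenes and both stereocentres are not touched.

**Compound list**

1 | honokiol, 3',5-diallylbiphenyl-2,4'-diol | C=CCc1ccc(O)c(-c2ccc(O)c(CC=C)c2)c1 | starting material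
2 | 4'-O-TIPS-honokiol, 4-allyl-2-[3-allyl-4-(triisopropylsilyloxy)phenyl]phenol | C=CCc1ccc(O)c(-c2ccc(O[Si](C(C)C)(C(C)C)C(C)C)c(CC=C)c2)c1 | intermediate
3 | (R)-(−)-α-phellandrene, (5R)-2-methyl-5-(propan-2-yl)cyclohexa-1,3-diene | CC1=CC[C@@H](C=C1)C(C)C | starting material
4 | piperityl (p-menth-1-en-3-yl) allyl cation as its tosylate ion pair, isopropyl-bearing centre as in 3 | [CH+]1C=C(C)CC[C@@H]1C(C)C.Cc1ccc(cc1)S(=O)(=O)[O-] | intermediate (not isolated)
5 | 4-allyl-2-[3-allyl-4-(triisopropylsilyloxy)phenyl]-6-[(1R,6R)-3-methyl-6-(propan-2-yl)cyclohex-2-en-1-yl]phenol | C=CCc1cc(-c2ccc(O[Si](C(C)C)(C(C)C)C(C)C)c(CC=C)c2)c(O)c([C@H]2C=C(C)CC[C@@H]2C(C)C)c1 | intermediate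
6 | 4-allyl-2-(3-allyl-4-hydroxyphenyl)-6-[(1R,6R)-3-methyl-6-(propan-2-yl)cyclohex-2-en-1-yl]phenol, aryl and isopropyl trans | C=CCc1cc(-c2ccc(O)c(CC=C)c2)c(O)c([C@H]2C=C(C)CC[C@@H]2C(C)C)c1 | target

**Totals and risks**

Total step count: 3. Longest linear sequence: 3 steps (1 → 2 → 5 → 6).

Most likely to fail, in this order:

The coupling (step 2). A single phenol is a much weaker carbon nucleophile than the resorcinols for which this diene coupling is established. Cation 4 may instead lose a proton to give achiral α-terpinene (which would also erode the enantiomeric purity) and p-cymene, or be captured by more diene; the product can also cyclise onto its ring C alkene if left in acid. The fallback sets out from 3 and 2 and comes back at 5. Dry HCl (1.0 equiv, CH2Cl2, −78 °C) is added across the diene of 3 to give trans-piperityl chloride F1, used cold and crude, since its allylic isomers feed the same ion pair. Separately, 2 is converted with NaH in toluene into the sodium phenolate of 2 F2. Mixing the two at 0 °C gives carbon alkylation at the only free ortho position of the phenolate, again anti to the isopropyl group, to give 5. This replaces acid catalysis on a weak neutral nucleophile by an anionic nucleophile in a non-polar medium without acid, so diene isomerisation and acid-driven cyclisation drop out.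

The silylation (step 1). The preference for the 4'-OH rests on a modest steric and acidity difference; the two mono-silyl ethers may form in similar amounts or separate poorly. The site of silylation is checked by NOE between the Si–CH signals and the ring B protons. The fallback sets out from 1 and comes back at 6 and drops the protecting group altogether. 1 (2 equiv) and 3 are coupled directly with TsOH·H2O in CH2Cl2, which gives 6 alongside the ring B regioisomer F3. The two are separated by preparative HPLC and the excess 1 is recovered.

The desilylation (step 3). The risk is small: incomplete cleavage, or loss of the electron-rich bisphenol to air oxidation if the medium turns basic. The fallback sets out from 1 and comes back at 6 and uses an ester instead of a silyl ether. Ac2O (1.0 equiv), Et3N, CH2Cl2 at −40 °C gives 4'-O-acetylhonokiol F4. Coupling with 3 under the conditions of step 2 gives the 4'-O-acetyl derivative of the target, F5; the acetoxy ring is electronically shut down, so ring A selectivity is even firmer. K2CO3 in MeOH at rt then removes the acetyl group to give 6.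

**Further compounds**

F1 | step 2 | trans-piperityl chloride, (3R,4R)-3-chloro-1-methyl-4-(propan-2-yl)cyclohex-1-ene | Cl[C@H]1C=C(C)CC[C@@H]1C(C)C
F2 | step 2 | sodium phenolate of 2, sodium 4-allyl-2-[3-allyl-4-(triisopropylsilyloxy)phenyl]phenolate | C=CCc1ccc([O-])c(-c2ccc(O[Si](C(C)C)(C(C)C)C(C)C)c(CC=C)c2)c1.[Na+]
F3 | step 1 | ring B regioisomer, 4-allyl-2-[3-allyl-4-hydroxy-5-((1R,6R)-3-methyl-6-(propan-2-yl)cyclohex-2-en-1-yl)phenyl]phenol | C=CCc1ccc(O)c(-c2cc(CC=C)c(O)c([C@H]3C=C(C)CC[C@@H]3C(C)C)c2)c1
F4 | step 3 | 4'-O-acetylhonokiol, 2-allyl-4-(5-allyl-2-hydroxyphenyl)phenyl acetate | C=CCc1ccc(O)c(-c2ccc(OC(C)=O)c(CC=C)c2)c1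
F5 | step 3 | 2-allyl-4-[5-allyl-2-hydroxy-3-((1R,6R)-3-methyl-6-(propan-2-yl)cyclohex-2-en-1-yl)phenyl]phenyl acetate | C=CCc1cc(-c2ccc(OC(C)=O)c(CC=C)c2)c(O)c([C@H]2C=C(C)CC[C@@H]2C(C)C)c1
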